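**Plan**
1. Cuts: the two acetates and the C9 carbinol lead back to a 9‑ketone. A transannular C4–C9 bond is then redrawn (retro‑Grob). After that C8–C9, C4–CH3 and C4–C5 are cut, leaving (S)‑carvone and a trisubstituted γ‑lactone aldehyde. In the aldehyde, C11–CH3 and C7–C8 are cut back to (S)‑5‑(hydroxymethyl)butenolide, MeI and MeOH.
2. Enabling feature (germacrane numbering): once C4–C9 is drawn, the arc C9–C10(Me)=C1–C2–C3–C4 is the six‑membered ring of carvone, with C9 its carbonyl carbon and C3 its isopropenyl carbon. The arc C4–C5–C6–C7–C8–C9 is a second six‑membered ring carrying the trans‑fused lactone O–C6–C7–C11–C12. C5 lies 1,3 to O9, so a leaving group on C5 and an alkoxide on C9 can cut the shared bond.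
3. Forward order: the lactone ring is present from the start and is joined to the carvone ring at C4–C5. Ring B then closes at C8–C9 to a cis‑decalin, and the fragmentation merges both carbocycles into the ten‑membered ring.
4. Stereochemistry: C6 comes from the butenolide, C7 from anti radical addition, C11 from kinetic protonation, and C3 from carvone (Criegee rearrangement with retention). The sacrificial centres C4 (methylation anti to isopropenyl), C5 (Felkin–Anh reduction) and C9 (lactone‑locked chair closure) encode the 4Z alkene. The 1(10)Z alkene is the cyclohexene bond of carvone, and the final C9 centre is set by CBS reduction.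

Key step: step 17

Remarks on the chemistry:
- All coupled intermediates carry the atom numbers of the target (C13 on C11, C14 on C10, C15 on C4). α is the face of H7 and β the face of H6.
- Compound 1 is assumed to be bought as the single (S) enantiomer.
- O3 is carried as the acetate that the Criegee rearrangement delivers. No β‑hydroxy ketone is therefore ever set free, and the axial C3 substituent of the decalin stays small.

**Step 1**
Reactants: 1 (S)-5-(hydroxymethyl)furan-2(5H)-one
Product: 2 (S)-5-[(tert-butyldimethylsilyloxy)methyl]furan-2(5H)-one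
Conditions: TBSCl, imidazole, DMF, 0 °C → rt
Reagents that add atoms: tert-butyldimethylsilyl chloride, CC(C)(C)[Si](C)(C)Cl
Why: Routine silylation of a primary alcohol that leaves C6 untouched and gives the bulky group that will shield one butenolide face.

**Step 2**
Reactants: 2 silyl butenolide; 3 methanol
Product: 4 (4R,5S)-5-[(TBSO)methyl]-4-(hydroxymethyl)dihydrofuran-2(3H)-one (C6/C7 trans)
Conditions: Ph2CO (cat.), degassed MeOH, hν (350 nm), rt
Reagents that add atoms: methanol (3), CO
Why: In this sensitised photochemical Giese-type conjugate addition, triplet benzophenone abstracts H from methanol and the nucleophilic hydroxymethyl radical should add to the β‑carbon C7 anti to the C6 side chain, forming C7–C8 and setting C7.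

**Step 3**
Reactants: 4 hydroxymethyl lactone
Product: 5 (4R,5S)-5-[(TBSO)methyl]-4-[(TBDPSO)methyl]dihydrofuran-2(3H)-one
Conditions: TBDPSCl, imidazole, DMF, rt
Reagents that add atoms: tert-butyldiphenylsilyl chloride, CC(C)(C)[Si](Cl)(c1ccccc1)c1ccccc1
Why: Silylation with the more acid-stable TBDPS group differentiates O8 from the TBS-protected oxygen on C5 and blocks translactonisation through O8.

**Step 4**
Reactants: 5 bis-silyl lactone; 6 iodomethane
Product: 8 (3S,4R,5S)-5-[(TBSO)methyl]-4-[(TBDPSO)methyl]-3-methyldihydrofuran-2(3H)-one (C13 trans to C8), via lithium enolate 7 (not isolated)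
Conditions: LDA, THF, −78 °C; MeI, −78 → −40 °C
Reagents that add atoms: iodomethane (6), CI
Why: In this lactone enolate alkylation, MeI should enter opposite the neighbouring C7 substituent and give the 3,4-trans lactone, which installs C13 but with C11 still in the wrong configuration.

**Step 5**
Reactants: 8 trans-methyl lactone
Product: 10 (3R,4R,5S)-5-[(TBSO)methyl]-4-[(TBDPSO)methyl]-3-methyldihydrofuran-2(3H)-one (C13 cis to C8), via lithium enolate 9 (not isolated)
Conditions: LDA, THF, −78 °C; then 2,6-di-tert-butyl-4-methylphenol in THF, −78 °C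
Reagents that add atoms: none
Why: In this kinetic protonation of a lactone enolate, the hindered phenol should deliver the proton to the face opposite the C7 CH2OTBDPS group, pushing the methyl group cis to C8 and giving the contra-thermodynamic 11R centre of the target.

**Step 6**
Reactants: 10 cis-methyl lactone
Product: 11 (3R,4R,5S)-4-[(TBDPSO)methyl]-5-(hydroxymethyl)-3-methyldihydrofuran-2(3H)-one
Conditions: CSA (10 mol %), MeOH/CH2Cl2 1:1, 0 °C
Reagents that add atoms: none
Why: Acid-catalysed methanolysis removes a primary TBS ether much faster than a primary TBDPS ether, and it cannot epimerise C11.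

**Step 7**
Reactants: 11 primary alcohol
Product: 12 (2S,3R,4R)-3-[(TBDPSO)methyl]-4-methyl-5-oxotetrahydrofuran-2-carbaldehyde
Conditions: Dess–Martin periodinane, CH2Cl2, 0 °C → rt
Reagents that add atoms: none
Why: Dess–Martin oxidation is neutral and stops at the aldehyde (C5), and the C6 centre next to it already holds its more stable trans arrangement.

**Step 8**
Reactants: 13 (S)-(+)-carvone; 12 lactone aldehyde
Product: 15 C4–C5 aldol adduct of carvone (C4/C5 epimer mixture), via carvone lithium dienolate 14 (not isolated)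
Conditions: LDA, THF, −78 °C; 12, −78 °C; AcOH quench at −78 °C
Reagents that add atoms: none
Why: In this directed aldol addition, kinetic α′-deprotonation of carvone gives the cross-conjugated dienolate, which should add to the aldehyde faster than it exchanges protons with the lactone, and the new C4 and C5 centres need no control because steps 9 and 10 erase them.

**Step 9**
Reactants: 15 aldol adduct
Product: 16 1,3-diketone (C5 and C9 ketones, enolisable C4–H)
Conditions: IBX, EtOAc, 75 °C
Reagents that add atoms: none
Why: IBX oxidation of β-hydroxy ketones stops at the 1,3-diketone and leaves alkenes, lactone and silyl ether alone.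

**Step 10**
Reactants: 16 1,3-diketone; 6 iodomethane
Product: 17 (3R,4S,6S,7R,11R)-4-methyl 1,3-diketone (C15 trans to the C3 isopropenyl group, C5 acyl cis to it)
Conditions: K2CO3, MeI, acetone, rt
Reagents that add atoms: iodomethane (6), CI
Why: In this C-alkylation of a stabilised 1,3-diketone enolate with a soft electrophile, allylic strain with the planar exocyclic acyl unit forces the isopropenyl group pseudo-axial, so MeI should enter from the opposite face and place C5 on the same face as the later O3.

**Step 11**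
Reactants: 17 quaternary diketone
Product: 18 (3R,4R,5S,6S,7R,11R)-5-hydroxy-9-ketone
Conditions: NaBH4, CH2Cl2/MeOH 1:1, −78 °C
Reagents that add atoms: none
Why: Under these cold, non-chelating conditions borohydride should reduce the saturated, acyloxy-activated C5 ketone ahead of the conjugated C9 ketone, and it should attack anti to both the C6–O bond (polar Felkin–Anh) and the C4–C9 acyl bond with C15 beside its path, two preferences that both lead to the 5S (5,6-threo) alcohol.

**Step 12**
Reactants: 18 C5 alcohol
Product: 19 5-mesylate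
Conditions: MsCl, Et3N, CH2Cl2, 0 °C
Reagents that add atoms: methanesulfonyl chloride, CS(=O)(=O)Cl
Why: Mesylation works on hindered secondary alcohols, and the resulting β-mesyloxy ketone cannot eliminate because C4 bears no hydrogen, so one group serves both as protection for O5 and as the later nucleofuge.

**Step 13**
Reactants: 19 mesylate; 3 methanol
Product: 22 (3S,4R,5S,6S,7R,11R)-3-acetate, via methoxy hydroperoxide 20 (not isolated), via peracetate 21 (not isolated)
Conditions: O3, CH2Cl2/MeOH, Sudan III, −78 °C; evaporate; Ac2O, Et3N, DMAP (cat.), CH2Cl2, 0 → 40 °C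
Reagents that add atoms: ozone, O=[O+][O-]; methanol (3), CO
Why: Ozone should take only the electron-rich isopropenyl alkene, methanol traps the carbonyl oxide, and acetylation triggers the Criegee rearrangement in which C3 migrates from carbon to oxygen with retention, so the carvone stereocentre becomes the 3S acetate of the target.

**Step 14**
Reactants: 22 acetate
Product: 23 C8 primary alcohol
Conditions: HF·pyridine, pyridine/THF, 0 °C → rt
Reagents that add atoms: none
Why: Buffered fluoride desilylation spares acetate, mesylate and lactone, and attack of O8 on C5 is not expected because it would require a trans-fused bicyclo[3.3.0] ring system.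

**Step 15**
Reactants: 23 C8 alcohol
Product: 24 C8 primary iodide
Conditions: I2, PPh3, imidazole, CH2Cl2, 0 °C → rt
Reagents that add atoms: iodine, II
Why: The Appel-type iodination converts the primary alcohol by SN2 under almost neutral conditions, while the neopentyl secondary mesylate is inert to iodide.

**Step 16**
Reactants: 24 iodo enone
Product: 26 (3S,4R,5S,6S,7S,9S,11R)-3-acetoxy-9-hydroxy-5-mesyloxy cis-decalin lactone (C4–C9 bridged germacr-1(10)-en-12,6-olide), via samarium alkoxide 25 (not isolated)
Conditions: SmI2 (2.2 equiv), NiI2 (2 mol %), THF, −20 °C; pH 7 buffer at −20 °C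
Reagents that add atoms: none
Why: In this intramolecular samarium Barbier reaction (6-exo-trig), nickel-assisted reduction of the iodide gives a C8 organosamarium that adds 1,2 to C9. The trans-lactone allows only the ring‑B chair with O6 and C11 equatorial, and C4 then holds C3 axial, so C10 must become equatorial and only the cis-decalin with the axial 9α‑OH can form.

**Step 17**
Reactants: 26 cis-decalin hydroxy mesylate
Product: 28 (1(10)Z,4Z,3S,6S,7S,11R)-3-acetoxy-9-oxogermacra-1(10),4-dien-12,6-olide, via potassium alkoxide 27 (not isolated)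
Conditions: KHMDS (1.0 equiv), THF, −78 → 0 °C
Reagents that add atoms: none
Why: KHMDS takes only the C9–OH proton, and in potassium alkoxide 27 the oxygen lone pair pushes into the C4–C9 σ bond, which is antiperiplanar to the equatorial C5–OMs bond, so C9=O formation, C4–C9 cleavage, C4=C5 formation and mesylate departure are concerted. The closest known reaction type is the Wharton-type Grob fragmentation of decalin 1,3-diol monosulfonates to cyclodecenones. No ring is closed by bond formation: the ten-membered carbocycle is the periphery left when the bond shared by the two six-membered rings is cut (ring expansion by fragmentation), and the γ-lactone is carried through unchanged. No stereocentre is made, C4, C5 and C9 turn sp2 and C3, C6, C7 and C11 are bystanders, so the selectivity needed is alkene geometry: the trans-fused lactone freezes ring B as the chair with O6, C11 and OMs equatorial, the cis ring fusion puts C3 axial on C4 and thus gauche to C6 across C4–C5, and that dihedral angle closes to the 4Z alkene, while C1=C10 keeps the Z geometry of the cyclohexene. Competing paths are shut by the substrate: C4 has no hydrogen, H6 is gauche and not anti to the mesylate, and O9 cannot reach the rear of the C5–O bond for oxetane closure. One equivalent of hindered base at low temperature is consumed by the hydroxyl group, which leaves C11–H, the acetate and the C2–H γ-protons of enone 28 untouched.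

**Step 18**
Reactants: 28 cyclodecadienone
Product: 29 (1(10)Z,4Z,3S,6S,7S,9R,11R)-3-acetoxy-9-hydroxygermacra-1(10),4-dien-12,6-olide
Conditions: (S)-2-methyl-CBS-oxazaborolidine (20 mol %), catecholborane, toluene, −78 °C; MeOH, pH 7 buffer
Reagents that add atoms: none
Why: In the Corey–Bakshi–Shibata 1,2-reduction the α-methylalkenyl side (C10) acts as the large group and C8H2 as the small one, so the (S)-catalyst should give the 9R alcohol, the same sense as peripheral attack on the conformer in which C9=O lies over C4=C5.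

**Step 19**
Reactants: 29 9R alcohol
Product: 30 (1(10)Z,4Z,3S,6S,7S,9R,11R)-3,9-diacetoxygermacra-1(10),4-dien-12,6-olide (CNP0226482.4)
Conditions: Ac2O, pyridine, DMAP (cat.), CH2Cl2, 0 °C → rt
Reagents that add atoms: acetic anhydride, CC(=O)OC(C)=O
Why: DMAP-catalysed acetylation of the secondary allylic alcohol proceeds with retention at C9 and is too mild to disturb C11.

**Compound list**
1 | (S)-5-(hydroxymethyl)furan-2(5H)-one | OC[C@H]1OC(=O)C=C1 | starting material
2 | (S)-5-[(tert-butyldimethylsilyloxy)methyl]furan-2(5H)-one | CC(C)(C)[Si](C)(C)OC[C@H]1OC(=O)C=C1 | intermediate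
3 | methanol | CO | starting material
4 | (4R,5S)-5-[(TBSO)methyl]-4-(hydroxymethyl)dihydrofuran-2(3H)-one | OC[C@@H]1[C@@H](CO[Si](C)(C)C(C)(C)C)OC(=O)C1 | intermediate
5 | (4R,5S)-5-[(TBSO)methyl]-4-[(TBDPSO)methyl]dihydrofuran-2(3H)-one | CC(C)(C)[Si](c2ccccc2)(c3ccccc3)OC[C@@H]1[C@@H](CO[Si](C)(C)C(C)(C)C)OC(=O)C1 | intermediate
6 | iodomethane | CI | starting material
7 | lithium enolate of 5 (not isolated) | CC(C)(C)[Si](c2ccccc2)(c3ccccc3)OC[C@@H]1[C@@H](CO[Si](C)(C)C(C)(C)C)OC(O[Li])=C1 | intermediate
8 | (3S,4R,5S)-3-methyl lactone, methyl trans to CH2OTBDPS | CC(C)(C)[Si](c2ccccc2)(c3ccccc3)OC[C@@H]1[C@@H](CO[Si](C)(C)C(C)(C)C)OC(=O)[C@H]1C | intermediate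
9 | lithium enolate of 8 (not isolated) | CC(C)(C)[Si](c2ccccc2)(c3ccccc3)OC[C@@H]1[C@@H](CO[Si](C)(C)C(C)(C)C)OC(O[Li])=C1C | intermediate
10 | (3R,4R,5S)-3-methyl lactone, methyl cis to CH2OTBDPS | CC(C)(C)[Si](c2ccccc2)(c3ccccc3)OC[C@@H]1[C@@H](CO[Si](C)(C)C(C)(C)C)OC(=O)[C@@H]1C | intermediate
11 | (3R,4R,5S)-4-[(TBDPSO)methyl]-5-(hydroxymethyl)-3-methyldihydrofuran-2(3H)-one | CC(C)(C)[Si](c2ccccc2)(c3ccccc3)OC[C@@H]1[C@@H](CO)OC(=O)[C@@H]1C | intermediate
12 | (2S,3R,4R)-3-[(TBDPSO)methyl]-4-methyl-5-oxotetrahydrofuran-2-carbaldehyde | CC(C)(C)[Si](c2ccccc2)(c3ccccc3)OC[C@@H]1[C@@H](C=O)OC(=O)[C@@H]1C | intermediate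
13 | (S)-(+)-carvone | CC1=CC[C@@H](CC1=O)C(C)=C | starting material
14 | carvone lithium dienolate, C4=C9(OLi) (not isolated) | CC1=CC[C@@H](C=C1O[Li])C(C)=C | intermediate
15 | aldol adduct: carvone ring bearing at C4 a CH(OH) group (C5) attached to lactone C6; 3S,6S,7R,11R, C4/C5 epimers | CC(=C)[C@H]1CC=C(C)C(=O)C1C(O)[C@H]2OC(=O)[C@H](C)[C@@H]2CO[Si](c3ccccc3)(c4ccccc4)C(C)(C)C | intermediate
16 | 1,3-diketone (C5=O, C9=O), C4 enolisable | CC(=C)[C@H]1CC=C(C)C(=O)C1C(=O)[C@H]2OC(=O)[C@H](C)[C@@H]2CO[Si](c3ccccc3)(c4ccccc4)C(C)(C)C | intermediate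
17 | (3R,4S,6S,7R,11R)-4-methyl 1,3-diketone, C15 trans to isopropenyl | CC(=C)[C@H]1CC=C(C)C(=O)[C@@]1(C)C(=O)[C@H]2OC(=O)[C@H](C)[C@@H]2CO[Si](c3ccccc3)(c4ccccc4)C(C)(C)C | intermediate
18 | (3R,4R,5S,6S,7R,11R)-5-hydroxy-9-ketone | CC(=C)[C@H]1CC=C(C)C(=O)[C@@]1(C)[C@H](O)[C@H]2OC(=O)[C@H](C)[C@@H]2CO[Si](c3ccccc3)(c4ccccc4)C(C)(C)C | intermediate
19 | 5-mesylate of 18 | CC(=C)[C@H]1CC=C(C)C(=O)[C@@]1(C)[C@H](OS(C)(=O)=O)[C@H]2OC(=O)[C@H](C)[C@@H]2CO[Si](c3ccccc3)(c4ccccc4)C(C)(C)C | intermediate
20 | α-methoxy hydroperoxide on the former isopropenyl carbon (not isolated) | COC(C)(OO)[C@H]1CC=C(C)C(=O)[C@@]1(C)[C@H](OS(C)(=O)=O)[C@H]2OC(=O)[C@H](C)[C@@H]2CO[Si](c3ccccc3)(c4ccccc4)C(C)(C)C | intermediate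
21 | peracetate of 20 (not isolated) | COC(C)(OOC(C)=O)[C@H]1CC=C(C)C(=O)[C@@]1(C)[C@H](OS(C)(=O)=O)[C@H]2OC(=O)[C@H](C)[C@@H]2CO[Si](c3ccccc3)(c4ccccc4)C(C)(C)C | intermediate
22 | (3S,4R,5S,6S,7R,11R)-3-acetoxy-5-mesyloxy-8-OTBDPS enone | CC(=O)O[C@H]1CC=C(C)C(=O)[C@@]1(C)[C@H](OS(C)(=O)=O)[C@H]2OC(=O)[C@H](C)[C@@H]2CO[Si](c3ccccc3)(c4ccccc4)C(C)(C)C | intermediate
23 | C8 primary alcohol | CC(=O)O[C@H]1CC=C(C)C(=O)[C@@]1(C)[C@H](OS(C)(=O)=O)[C@H]2OC(=O)[C@H](C)[C@@H]2CO | intermediate
24 | C8 primary iodide | CC(=O)O[C@H]1CC=C(C)C(=O)[C@@]1(C)[C@H](OS(C)(=O)=O)[C@H]2OC(=O)[C@H](C)[C@@H]2CI | intermediate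
25 | C9 samarium(III) alkoxide of 26 (not isolated) | CC(=O)O[C@H]1CC=C(C)[C@@]3(O[Sm](I)I)C[C@@H]2[C@@H]([C@@H](OS(C)(=O)=O)[C@@]13C)OC(=O)[C@@H]2C | intermediate
26 | (3S,4R,5S,6S,7S,9S,11R) cis-decalin lactone: 9α-OH (axial), 5β-OMs (equatorial), 4α-Me, 3β-OAc, trans-fused 12,6-lactone | CC(=O)O[C@H]1CC=C(C)[C@@]3(O)C[C@@H]2[C@@H]([C@@H](OS(C)(=O)=O)[C@@]13C)OC(=O)[C@@H]2C | intermediate
27 | C9 potassium alkoxide of 26 (not isolated) | CC(=O)O[C@H]1CC=C(C)[C@@]3(O[K])C[C@@H]2[C@@H]([C@@H](OS(C)(=O)=O)[C@@]13C)OC(=O)[C@@H]2C | intermediate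
28 | (1(10)Z,4Z,3S,6S,7S,11R)-3-acetoxy-9-oxogermacra-1(10),4-dien-12,6-olide | CC(=O)O[C@H]1C/C=C(/C)C(=O)C[C@@H]2[C@@H](/C=C\1C)OC(=O)[C@@H]2C | intermediate
29 | (1(10)Z,4Z,3S,6S,7S,9R,11R)-3-acetoxy-9-hydroxygermacra-1(10),4-dien-12,6-olide | CC(=O)O[C@H]1C/C=C(/C)[C@H](O)C[C@@H]2[C@@H](/C=C\1C)OC(=O)[C@@H]2C | intermediate
30 | (1(10)Z,4Z,3S,6S,7S,9R,11R)-3,9-diacetoxygermacra-1(10),4-dien-12,6-olide (CNP0226482.4) | CC(=O)O[C@H]1C/C=C(/C)[C@H](OC(C)=O)C[C@@H]2[C@@H](/C=C\1C)OC(=O)[C@@H]2C | target

**Step count**
Total steps: 19. Longest linear sequence: 19 steps (1 → 30). Carvone 13 enters at step 8 without prior steps.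

**Steps most likely to fail**

Step 16. Several processes could outrun the hindered 1,2-addition:
- single-electron reduction of the conjugated C9 ketone (ketyl coupling or 1,4-reduction);
- protonation of the C8 organosamarium;
- early fragmentation of the samarium alkoxide, which would expose the enone product to reductant.

The fallback makes C8 an acyl-anion donor instead of a reductively generated carbanion. It sets out from 23. Dess–Martin oxidation would give the C8 aldehyde F1. A triazolium-carbene-catalysed intramolecular crossed aldehyde–ketone benzoin reaction (Et3N, THF) would close C8–C9 under the same chair constraint, giving the 8-oxo cis-decalin acyloin F2. NaBH4 at low temperature would give the 8,9-diol F3. PhOC(S)Cl/pyridine would acylate only the secondary hydroxyl, giving the 8-O-phenyl thionocarbonate F4. Barton–McCombie deoxygenation (Bu3SnH, AIBN, toluene) would then return to the route at 26.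

Step 11. Three things may go wrong: poor facial selectivity of hydride delivery at C5, co-reduction of C9, or retro-Claisen cleavage of the non-enolisable 1,3-diketone by methoxide. The fallback hands stereocontrol to a catalyst and gives up chemoselectivity on purpose. It sets out from 17. Excess catecholborane with (S)-Me-CBS in toluene, a non-nucleophilic medium, treats quaternary C4 as the large group at C5. This would reduce both ketones to the 5S,9ξ-diol F5. MnO2 in CH2Cl2 would then re-oxidise only the allylic C9 carbinol and rejoin the route at 18.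

Step 18. The medium ring may present only one carbonyl face, so that conformational bias overrides the catalyst, or conjugate reduction may compete. The fallback accepts the ring's own preference and corrects it by inversion. It sets out from 28. Luche reduction (NaBH4, CeCl3, MeOH, −78 °C) would give the 9S allylic alcohol F6. A Mitsunobu reaction with acetic acid (PPh3, DIAD, toluene) would invert C9 and install the acetate in one operation, rejoining the route at 30.

**Further compounds**
F1 | step 16 | C8 aldehyde of 23 | CC(=O)O[C@H]1CC=C(C)C(=O)[C@@]1(C)[C@H](OS(C)(=O)=O)[C@H]2OC(=O)[C@H](C)[C@@H]2C=O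
F2 | step 16 | 8-oxo-9-hydroxy cis-decalin lactone (acyloin) | CC(=O)O[C@H]1CC=C(C)[C@@]3(O)C(=O)[C@@H]2[C@@H]([C@@H](OS(C)(=O)=O)[C@@]13C)OC(=O)[C@@H]2C
F3 | step 16 | 8,9-dihydroxy cis-decalin lactone (C8 epimers) | CC(=O)O[C@H]1CC=C(C)[C@@]3(O)C(O)[C@@H]2[C@@H]([C@@H](OS(C)(=O)=O)[C@@]13C)OC(=O)[C@@H]2C
F4 | step 16 | 8-O-phenyl thionocarbonate of F3 | CC(=O)O[C@H]1CC=C(C)[C@@]3(O)C(OC(=S)Oc4ccccc4)[C@@H]2[C@@H]([C@@H](OS(C)(=O)=O)[C@@]13C)OC(=O)[C@@H]2C
F5 | step 11 | 5S,9ξ-diol from 17 | CC(=C)[C@H]1CC=C(C)C(O)[C@@]1(C)[C@H](O)[C@H]2OC(=O)[C@H](C)[C@@H]2CO[Si](c3ccccc3)(c4ccccc4)C(C)(C)C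
F6 | step 18 | 9S epimer of 29 | CC(=O)O[C@H]1C/C=C(/C)[C@@H](O)C[C@@H]2[C@@H](/C=C\1C)OC(=O)[C@@H]2C
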